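At 30 h we have to say how much target stands in the flask and which remedy pays. Our evidence is the flask's own run so far, called west.

the same everywhere: starting material 22 mM; partner 1.05 equiv

| flask | protic impurity | remark | time |
|---|---|---|---|
| west | 22 mM | the very flask that is asked about, followed so far |  |
| flask | 22.0 mM |  | 30 h |

- west (time / h: target / %): 2.00: 12.5; 6.00: 17.3; 12.0: 18.3; 15.0: 18.0; 25.0: 17.6

(scatter of a reading: 0.3 percentage points)

- what is taken out of target is counted as made
- additions bring no volume worth counting

- ash: at 30 h add partner, 50.0% of the amount charged, then wait 30 h
- elm: at 30 h add starting material, 50.0% of the amount charged, then wait 30 h
- cedar: change nothing and wait 30 h more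
- larch: at 30 h take out 90% of the target then present, then wait 30 h

- target, in percent of the starting material first charged, at 30 h
- the remedy with the largest gain of target, or "none" below 2 percentage points (ash / elm / cedar / larch / none)
- target present, with what was taken out counted in, in percent of the starting material first charged, after elm
- target present, with what was taken out counted in, in percent of the starting material first charged, after larch

We suppose that the protic impurity destroys partner one for one, and that each target costs one partner. Take the partner charged, subtract the protic impurity charged, and divide by the starting material charged. This gives 5.00%, the partner surplus: the share of the starting material that can still couple once the impurity has taken its full claim. The flask's surplus is far smaller than the partner charge, so the flask sits close to the crossing at zero, where control passes to the impurity.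

One number is not enough, though. The west readings stop rising near 12.0 h and stand at 18.0% at 15.0 h, above the surplus. So coupling won part of the race, and if the stall marks the end of the partner, impurity equal to at least 13.0% of the starting material charged remains unused.

We take the stall as the loss of the partner, and a scatter of 0.3 percentage points shows no firm fall afterwards. Our reckoning therefore holds the target at the mean of the last readings, 18.0%. Cedar and elm bring no partner, and larch merely counts in what it removes, so we expect each to stay at that level. Ash lifts the surplus to 57.5%, so we choose ash.

The forecast, a different reckoning, gives 17.3% now, 15.9% after elm and 17.2% after larch, each below our level, and it names ash: “Ash supplies fresh partner”.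

The flask gives 18.0%. Ash is best, gaining 32 points. Elm ends at 18.0%, and larch at 22.6%, which is 4.6 points above our figure.

    partner + intermediate → target (k = 0.0400 M⁻¹ s⁻¹)
    partner + protic impurity → quenched reagent (k = 0.0210 M⁻¹ s⁻¹)
    target ⇌ isomer of the product (K = 0.400, k = 1.20 × 10⁻⁴ s⁻¹)
    starting material → intermediate (k = 5.10 × 10⁻⁵ s⁻¹)

At 30 h the flask holds 0% of its partner, the limiting reagent, and 20% of its impurity. The surplus plus that unused impurity, per starting material, comes to 25.2%, and target and isomer of the product together hold 25.2%. In the neighbouring flask, the same recipe with 88 mM of starting material, the surplus is 80.0%. There the impurity stands at 0% and the quenched reagent at 22.0 mM. Target reaches 57.1% and isomer of the product 22.9%, together 80.0%, while intermediate holds 19.6%.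

(All runs are simulated from invented constants.)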